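**Plan**

- Retrosynthetic cuts, in order: C12–C13 (sp3–sp2 coupling to a preformed acetoxy enoate), C8=C17 (methylenation of a C8 ketone), O–CH3, then ring A at C3–C4, then C9–C11 and C10–C1, back to (1S,5S)-verbenone.
- Forward: ring B is the six-membered ring of verbenone; conjugate allylation builds quaternary C10, enolate alkylation adds C11–C12, and Wacker oxidation plus enol silylation turn the allyl arm into a 2-silyloxyallyl nucleophile (C1–C2–C3).
- Ring A closes last. The enabling feature is that C4 is 1,3 to C7 across ring B and C7 is alpha to the C8 carbonyl, so C4 can be stored as the CMe2 bridge of a cyclobutane (C4–C5–C6–C7); opening it gives a C4 cation and a C7=C8 enol ether, and the C2 oxygen makes C3 the enol ether terminus that captures C4.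
- Stereochemistry: C5 comes from verbenone; C10 from addition anti to the CMe2 bridge, which also fixes the trans ring fusion; C2 from thermodynamic (equatorial) ketone reduction; C9 from enolate equilibration; 13Z from an E enol tosylate coupled with retention.

Key step: step 5

Remark: commercial (1S,5S)-(−)-verbenone is assumed to be of high enantiomeric purity, since its C5 centre is the only source of absolute configuration. Labdane numbering is used throughout; verbenone C1, C2, C3, C4, C5, C6, C7 become C7, C8, C9, C10, C5, C4, C6.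

Step 1
Reactants: 1 (1S,5S)-(−)-verbenone
Product: 2 4-allyl-4,6,6-trimethyl-2-(trimethylsilyloxy)bicyclo[3.1.1]hept-2-ene (allyl anti to the CMe2 bridge)
Conditions: allylMgBr, CuBr·SMe2, LiCl, TMSCl, THF, −78 °C; Et3N/pentane work-up
Reagents that add atoms: allylmagnesium bromide C=CC[Mg]Br; chlorotrimethylsilane C[Si](C)(C)Cl
Why: Allylcopper activated by chlorotrimethylsilane adds 1,4 even to beta,beta-disubstituted enones, and on verbenone it should enter C10 from the face opposite the overhanging CMe2 bridge, so the new C10–C1 bond is trans to the C5–C4 bond (this sets C10 and the later trans ring fusion) and the enolate is trapped as the C8–C9 silyl enol ether.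

Step 2
Reactants: 2 silyl enol ether
Product: 4 methyl 2-[4-allyl-4,6,6-trimethyl-2-oxobicyclo[3.1.1]hept-3-yl]acetate (CH2CO2Me cis to allyl; both anti to the CMe2 bridge), via lithium enolate 3 (not isolated)
Conditions: MeLi, THF, 0 °C; then BrCH2CO2Me, HMPA, −78 to −20 °C
Reagents that add atoms: methyl bromoacetate COC(=O)CBr
Why: Methyllithium cleavage of the silyl enol ether gives the regiodefined lithium enolate (the other alpha carbon is a bridgehead and cannot enolise), which is C-alkylated by the reactive alpha-bromo ester anti to the CMe2 bridge; the C9 configuration so formed (side chain trans to the C10 methyl) is corrected by equilibration in step 9.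

Step 3
Reactants: 4 allyl keto ester
Product: 5 methyl 2-[4,6,6-trimethyl-2-oxo-4-(2-oxopropyl)bicyclo[3.1.1]hept-3-yl]acetate
Conditions: PdCl2 (cat.), CuCl, O2 (1 atm), DMF/H2O, rt
Reagents that add atoms: water O
Why: Tsuji–Wacker oxidation converts the monosubstituted terminal alkene with Markovnikov selectivity into the methyl ketone (C2=O, C3 methyl) and should leave ketone, ester and cyclobutane untouched.

Step 4
Reactants: 5 diketo ester
Product: 7 methyl 2-[4,6,6-trimethyl-2-oxo-4-(2-triisopropylsilyloxyprop-2-enyl)bicyclo[3.1.1]hept-3-yl]acetate, via lithium enolate 6 (not isolated)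
Conditions: LDA (lithium diisopropylamide), THF, −78 °C; then TIPSOTf, −78 °C
Reagents that add atoms: triisopropylsilyl trifluoromethanesulfonate CC(C)[Si](OS(=O)(=O)C(F)(F)F)(C(C)C)C(C)C
Why: Kinetic deprotonation by the hindered amide should occur at the unhindered C3 methyl (the C8 ketone can enolise only at the hindered C9 methine and the ester is less acidic), and O-silylation gives the terminal 2-silyloxyallyl unit needed for ring closure.

Step 5
Reactants: 7 silyl enol ether cyclobutyl ketone
Product: 9 methyl 2-oxo-8-(triisopropylsilyloxy)-9-epi-13,14,15,16,17-pentanorlabd-7-en-12-oate (trans-fused decalin; C5 and C10 as in the target; CH2CO2Me trans to the C10 methyl), via tertiary C4 cation 8 (not isolated)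
Conditions: TIPSOTf (cat.), 2,6-di-tert-butyl-4-methylpyridine (cat.), CH2Cl2, −78 to 0 °C
Reagents that add atoms: none
Why: Proposed new method: the silyl triflate silylates the C8 carbonyl oxygen, the activated ketone undergoes Grob-type heterolysis of the strained cyclobutane bond C7–C4 to give the C7=C8 silyl enol ether and the tertiary C4 cation, the C3 terminus of the 2-silyloxyallyl arm attacks this cation, and the resulting C2 silyloxocarbenium ion returns its silyl group to triflate, so the step is a chain isomerisation that leaves C2 as a free ketone and C8 masked. The closest known reaction types are the Lewis-acid ring opening of nopinone-type cyclobutyl ketones to tertiary p-menthane cations and the Lewis-acid tert-alkylation of silyl enol ethers by tertiary halides; their union in one step is not precedented. Ring A closes in a 6-endo-trig sense at the enol ether (C3 onto the exocyclic cation C4) through a chair transition state. No new stereocentre is formed; the trans ring fusion is inherited from the trans arrangement of the C5–C4 and C10–C1 bonds on ring B set in step 1, which can meet only as the diequatorial trans-fused chair. The step needs carbon capture of the cation to beat proton loss to an isopropenyl group and aldol-type attack of the enol ether on the activated C8 carbonyl; the nucleophilicity of the enol ether, the six-membered chair geometry and the irreversible release of cyclobutane strain should secure this.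

Step 6
Reactants: 9 keto ester silyl enol ether
Product: 10 8-(triisopropylsilyloxy)-9-epi-13,14,15,16,17-pentanorlabd-7-ene-2,12-diol (2-OH equatorial, trans to the C10 methyl)
Conditions: Li, NH3 (l), THF, EtOH, −78 to −33 °C; NH4Cl
Reagents that add atoms: none
Why: Dissolving-metal reduction gives the thermodynamically preferred alcohol, here the equatorial C2–OH, because the axial position is flanked by the syn-axial methyls on C4 and C10 (a hydride would attack the open face and give the axial epimer); the same Bouveault–Blanc-type conditions reduce the methyl ester to the C12 alcohol while the silyl enol ether is inert.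

Step 7
Reactants: 10 diol
Product: 11 12-(tert-butyldimethylsilyloxy)-8-(triisopropylsilyloxy)-9-epi-13,14,15,16,17-pentanorlabd-7-en-2-ol
Conditions: TBSCl, imidazole, CH2Cl2, 0 °C
Reagents that add atoms: tert-butyldimethylsilyl chloride CC(C)(C)[Si](C)(C)Cl
Why: The unhindered primary C12 hydroxyl should be silylated much faster than the secondary C2 hydroxyl.

Step 8
Reactants: 11 secondary alcohol
Product: 12 12-(tert-butyldimethylsilyloxy)-2-methoxy-8-(triisopropylsilyloxy)-9-epi-13,14,15,16,17-pentanorlabd-7-ene
Conditions: NaH, MeI, THF, 0 °C to rt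
Reagents that add atoms: iodomethane CI
Why: Williamson etherification of the equatorial C2 alkoxide; both silyl groups are stable to sodium hydride.

Step 9
Reactants: 12 bis-silyl methyl ether
Product: 14 12-hydroxy-2-methoxy-13,14,15,16,17-pentanorlabdan-8-one (C9 side chain equatorial, cis to the C10 methyl), via 9-epi keto alcohol 13 (not isolated)
Conditions: TBAF, THF, 0 °C to rt; then NaOMe (cat.), MeOH, rt
Reagents that add atoms: none
Why: Fluoride removes both silicon groups to release the C8 ketone and the C12 alcohol, and methoxide then equilibrates C9 through the C8–C9 enolate to the epimer with the side chain equatorial and cis to the C10 methyl (also the product of axial protonation anti to that methyl), which sets C9.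

Step 10
Reactants: 14 keto alcohol
Product: 15 2-methoxy-13,14,15,16-tetranorlabd-8(17)-en-12-ol
Conditions: Ph3PCH3Br, KOtBu, toluene, 90 °C
Reagents that add atoms: methyltriphenylphosphonium bromide C[P+](c1ccccc1)(c1ccccc1)c1ccccc1.[Br-]
Why: Wittig methylenation of the hindered C8 ketone with excess ylide at elevated temperature is the standard way to the C8(17) exocyclic methylene in this decalin series; the free alcohol is carried as its alkoxide.

Step 11
Reactants: 15 primary alcohol
Product: 16 12-iodo-2-methoxy-13,14,15,16-tetranorlabd-8(17)-ene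
Conditions: I2, PPh3, imidazole, CH2Cl2, 0 °C to rt
Reagents that add atoms: iodine II
Why: Appel-type iodination of the primary alcohol under neutral conditions should leave the exocyclic alkene and the methyl ether untouched.

Step 12
Reactants: 17 tert-butyl 4-chloro-3-oxobutanoate
Product: 18 tert-butyl 4-acetoxy-3-oxobutanoate
Conditions: KOAc, KI (cat.), acetone, reflux
Reagents that add atoms: potassium acetate CC(=O)[O-].[K+]
Why: SN2 displacement of the activated alpha-chloro ketone by acetate.

Step 13
Reactants: 18 beta-keto ester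
Product: 19 tert-butyl (E)-4-acetoxy-3-(p-toluenesulfonyloxy)but-2-enoate
Conditions: TsCl, N-methylimidazole, Et3N, CH2Cl2, 0 °C
Reagents that add atoms: p-toluenesulfonyl chloride Cc1ccc(cc1)S(Cl)(=O)=O
Why: Enol tosylation of a beta-keto ester under non-chelating amine conditions should give the E enol tosylate (sulfonate trans to the ester), so CH2OAc and the ester are cis as C13 requires.

Step 14
Reactants: 16 primary iodide; 19 E enol tosylate
Product: 21 tert-butyl (13Z)-16-acetoxy-2-methoxylabda-8(17),13-dien-15-oate, via alkylzinc iodide 20 (not isolated)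
Conditions: Zn dust, LiCl, THF, 40 °C; then 19, Pd(OAc)2 (cat.), SPhos (cat.), THF, rt
Reagents that add atoms: none
Why: Direct zinc insertion into the primary iodide and Negishi coupling of the alkylzinc with the enol tosylate form C12–C13 with retention of alkene geometry, so the E tosylate gives the 13Z enoate; acetate and tert-butyl ester tolerate the organozinc.

Step 15
Reactants: 21 tert-butyl ester
Product: 23 (2R,5R,9R,10R,13Z)-16-acetoxy-2-methoxylabda-8(17),13-dien-15-oic acid (target), via trimethylsilyl ester 22 (not isolated)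
Conditions: TMSOTf, 2,6-lutidine, CH2Cl2, 0 °C; then H2O (pH 4 buffer)
Reagents that add atoms: none
Why: Silyl triflate with 2,6-lutidine converts the tert-butyl ester into the silyl ester with loss of isobutene under buffered, non-protic conditions that should spare the allylic acetate and the acid-sensitive exocyclic alkene, and aqueous work-up frees the acid.

**Compound list**

1 | (1S,5S)-(−)-verbenone, (1S,5S)-4,6,6-trimethylbicyclo[3.1.1]hept-3-en-2-one | CC1=CC(=O)[C@H]2C[C@@H]1C2(C)C | starting material
2 | 4-allyl-4,6,6-trimethyl-2-(trimethylsilyloxy)bicyclo[3.1.1]hept-2-ene, bridgeheads as in 1, allyl anti to the CMe2 bridge | C[C@]1(CC=C)C=C(O[Si](C)(C)C)[C@H]2C[C@@H]1C2(C)C | intermediate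
3 | lithium enolate corresponding to 2 | C[C@]1(CC=C)C=C(O[Li])[C@H]2C[C@@H]1C2(C)C | intermediate
4 | methyl 2-[4-allyl-4,6,6-trimethyl-2-oxobicyclo[3.1.1]hept-3-yl]acetate, allyl and CH2CO2Me both anti to the CMe2 bridge | C[C@]1(CC=C)[C@@H](CC(=O)OC)C(=O)[C@H]2C[C@@H]1C2(C)C | intermediate
5 | methyl 2-[4,6,6-trimethyl-2-oxo-4-(2-oxopropyl)bicyclo[3.1.1]hept-3-yl]acetate, configuration as in 4 | C[C@]1(CC(C)=O)[C@@H](CC(=O)OC)C(=O)[C@H]2C[C@@H]1C2(C)C | intermediate
6 | terminal lithium enolate of the methyl ketone of 5 | C[C@]1(CC(=C)O[Li])[C@@H](CC(=O)OC)C(=O)[C@H]2C[C@@H]1C2(C)C | intermediate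
7 | methyl 2-[4,6,6-trimethyl-2-oxo-4-(2-triisopropylsilyloxyprop-2-enyl)bicyclo[3.1.1]hept-3-yl]acetate, configuration as in 4 | C[C@]1(CC(=C)O[Si](C(C)C)(C(C)C)C(C)C)[C@@H](CC(=O)OC)C(=O)[C@H]2C[C@@H]1C2(C)C | intermediate
8 | ring-opened tertiary C4 cation: cyclohexene with C7=C8 silyl enol ether, C5 bearing the CMe2 cation, C10 bearing methyl and the 2-silyloxyallyl arm | C[C+](C)[C@H]1CC=C(O[Si](C(C)C)(C(C)C)C(C)C)[C@H](CC(=O)OC)[C@]1(C)CC(=C)O[Si](C(C)C)(C(C)C)C(C)C | intermediate
9 | methyl 2-oxo-8-(triisopropylsilyloxy)-9-epi-13,14,15,16,17-pentanorlabd-7-en-12-oate, trans-fused, C5 and C10 as in the target, CH2CO2Me trans to the C10 methyl | CC(C)[Si](C(C)C)(C(C)C)OC1=CC[C@@H]2C(C)(C)CC(=O)C[C@@]2(C)[C@H]1CC(=O)OC | intermediate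
10 | 8-(triisopropylsilyloxy)-9-epi-13,14,15,16,17-pentanorlabd-7-ene-2,12-diol, 2-OH equatorial (trans to the C10 methyl) | CC(C)[Si](C(C)C)(C(C)C)OC1=CC[C@@H]2C(C)(C)C[C@@H](O)C[C@@]2(C)[C@H]1CCO | intermediate
11 | 12-O-TBS ether of 10 | CC(C)[Si](C(C)C)(C(C)C)OC1=CC[C@@H]2C(C)(C)C[C@@H](O)C[C@@]2(C)[C@H]1CCO[Si](C)(C)C(C)(C)C | intermediate
12 | 2-O-methyl ether of 11 | CC(C)[Si](C(C)C)(C(C)C)OC1=CC[C@@H]2C(C)(C)C[C@@H](OC)C[C@@]2(C)[C@H]1CCO[Si](C)(C)C(C)(C)C | intermediate
13 | 12-hydroxy-2-methoxy-9-epi-13,14,15,16,17-pentanorlabdan-8-one (side chain axial, trans to the C10 methyl) | O=C1CC[C@@H]2C(C)(C)C[C@@H](OC)C[C@@]2(C)[C@H]1CCO | intermediate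
14 | 12-hydroxy-2-methoxy-13,14,15,16,17-pentanorlabdan-8-one (side chain equatorial, cis to the C10 methyl; all centres as in the target) | O=C1CC[C@@H]2C(C)(C)C[C@@H](OC)C[C@@]2(C)[C@@H]1CCO | intermediate
15 | 2-methoxy-13,14,15,16-tetranorlabd-8(17)-en-12-ol, centres as in the target | C=C1CC[C@@H]2C(C)(C)C[C@@H](OC)C[C@@]2(C)[C@@H]1CCO | intermediate
16 | 12-iodo-2-methoxy-13,14,15,16-tetranorlabd-8(17)-ene | C=C1CC[C@@H]2C(C)(C)C[C@@H](OC)C[C@@]2(C)[C@@H]1CCI | intermediate
17 | tert-butyl 4-chloro-3-oxobutanoate | ClCC(=O)CC(=O)OC(C)(C)C | starting material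
18 | tert-butyl 4-acetoxy-3-oxobutanoate | CC(=O)OCC(=O)CC(=O)OC(C)(C)C | intermediate
19 | tert-butyl (E)-4-acetoxy-3-(p-toluenesulfonyloxy)but-2-enoate | Cc1ccc(cc1)S(=O)(=O)O/C(=C/C(=O)OC(C)(C)C)COC(C)=O | intermediate
20 | alkylzinc iodide from 16 (C12–ZnI) | C=C1CC[C@@H]2C(C)(C)C[C@@H](OC)C[C@@]2(C)[C@@H]1CC[Zn]I | intermediate
21 | tert-butyl (13Z)-16-acetoxy-2-methoxylabda-8(17),13-dien-15-oate | C=C1CC[C@@H]2C(C)(C)C[C@@H](OC)C[C@@]2(C)[C@@H]1CC/C(=C/C(=O)OC(C)(C)C)COC(C)=O | intermediate
22 | trimethylsilyl (13Z)-16-acetoxy-2-methoxylabda-8(17),13-dien-15-oate | C=C1CC[C@@H]2C(C)(C)C[C@@H](OC)C[C@@]2(C)[C@@H]1CC/C(=C/C(=O)O[Si](C)(C)C)COC(C)=O | intermediate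
23 | (2R,5R,9R,10R,13Z)-16-acetoxy-2-methoxylabda-8(17),13-dien-15-oic acid | C=C1CC[C@@H]2C(C)(C)C[C@@H](OC)C[C@@]2(C)[C@@H]1CC/C(=C/C(=O)O)COC(C)=O | target

**Step count and risks**

Total step count: 15. Longest linear sequence: 13 (steps 1 to 11, 14 and 15, from verbenone).

Steps most likely to fail:

1. Step 5 (proposed new method). What may go wrong: the C4 cation loses a proton to an isopropenyl group, or the enol ether attacks the activated C8 carbonyl in an aldol sense before the cyclobutane opens. Fallback with known reactions, separating the two events: setting out from diketone 5, anhydrous HCl with ZnCl2 in CH2Cl2 opens the cyclobutane in the manner known for nopinone-type ketones and stores the cation as the monocyclic tertiary chloride F1. Double kinetic enolisation (LDA, 2 equiv, then TIPSOTf, THF, −78 °C) gives the bis(silyl enol ether) chloride F2. Catalytic ZnBr2 in CH2Cl2 then ionises the tertiary chloride and the C3 enol ether terminus alkylates it (Lewis-acid tert-alkylation of a silyl enol ether), which returns to the route at compound 9.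

2. Step 6. What may go wrong: the basic dissolving-metal medium cleaves the silyl enol ether and the freed C8 ketone is over-reduced, or ester reduction is incomplete. Fallback that separates the two reductions: setting out from 9, SmI2 in THF/HMPA with i-PrOH reduces only the C2 ketone by electron transfer to the equatorial hydroxy ester F3. NaH/MeI gives the methyl ether ester F4, and LiAlH4 in THF at 0 °C reduces the ester to the primary alcohol F5 with the silyl enol ether intact. TBAF followed by NaOMe/MeOH then returns to the route at compound 14.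

3. Step 14. What may go wrong: alkene geometry erodes during enol tosylate formation or coupling, or oxidative addition into the enol tosylate is sluggish. Fallback in which a ring enforces the geometry: setting out from iodide 16, the alkylzinc iodide 20 is coupled (Pd(PPh3)4, THF) with commercial 4-bromofuran-2(5H)-one to give the butenolide F6, in which C15 and C16 are necessarily cis. LiOH in THF/H2O opens the lactone to the lithium hydroxy carboxylate F7. This is acetylated as the salt (Ac2O, pyridine, DMAP, 0 °C) and acidified to pH 4, which returns to the route at target 23.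

**Further compounds**

F1 | step 5 | methyl 2-[3-(2-chloropropan-2-yl)-2-methyl-6-oxo-2-(2-oxopropyl)cyclohexyl]acetate (ring-opened tertiary chloride; C5 and C10 as in 8) | CC(C)(Cl)[C@H]1CCC(=O)[C@H](CC(=O)OC)[C@]1(C)CC(C)=O
F2 | step 5 | bis(triisopropylsilyl enol ether) of F1 (C7=C8 and C2=C3) | CC(C)(Cl)[C@H]1CC=C(O[Si](C(C)C)(C(C)C)C(C)C)[C@H](CC(=O)OC)[C@]1(C)CC(=C)O[Si](C(C)C)(C(C)C)C(C)C
F3 | step 6 | methyl 2-hydroxy-8-(triisopropylsilyloxy)-9-epi-13,14,15,16,17-pentanorlabd-7-en-12-oate (2-OH equatorial) | CC(C)[Si](C(C)C)(C(C)C)OC1=CC[C@@H]2C(C)(C)C[C@@H](O)C[C@@]2(C)[C@H]1CC(=O)OC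
F4 | step 6 | methyl 2-methoxy-8-(triisopropylsilyloxy)-9-epi-13,14,15,16,17-pentanorlabd-7-en-12-oate | CC(C)[Si](C(C)C)(C(C)C)OC1=CC[C@@H]2C(C)(C)C[C@@H](OC)C[C@@]2(C)[C@H]1CC(=O)OC
F5 | step 6 | 2-methoxy-8-(triisopropylsilyloxy)-9-epi-13,14,15,16,17-pentanorlabd-7-en-12-ol | CC(C)[Si](C(C)C)(C(C)C)OC1=CC[C@@H]2C(C)(C)C[C@@H](OC)C[C@@]2(C)[C@H]1CCO
F6 | step 14 | 2-methoxylabda-8(17),13-dien-15,16-olide (4-substituted furan-2(5H)-one) | C=C1CC[C@@H]2C(C)(C)C[C@@H](OC)C[C@@]2(C)[C@@H]1CCC1=CC(=O)OC1
F7 | step 14 | lithium (13Z)-16-hydroxy-2-methoxylabda-8(17),13-dien-15-oate | C=C1CC[C@@H]2C(C)(C)C[C@@H](OC)C[C@@]2(C)[C@@H]1CC/C(=C/C(=O)[O-])CO.[Li+]
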